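**Retrosynthetic overview**
1. Enabling feature: in each outer ring the carbinol carbon is bonded to a CMe2 carbon that sits on the ring-fusion CH, para to the methyl-bearing carbon of the inner ring (ring E: C21–C22–C17, methyl on C14; ring A: C3–C4–C5, methyl on C8). Cutting C21–C22 and C3–C4 turns each CMe2 into isopropenyl + H•, each CHOH into CHO, and rings D and B into p-menthane (carvone) rings.
2. Endgame: C11≡C12 → CH2CH2 (H2) ⇐ 8-en-7-one by allylic 1,3-transposition of a C9 carbinol, then MnO2 ⇐ the tetracycle from the key step.
3. Key step: a two-fold MHAT radical 6-exo closure (isopropenyl → tertiary radical → aldehyde) closes rings E and A together on a bis-monocyclic dialdehyde. The sp3 C9 (silyloxy, alkynyl) is a temporary conformational lock for ring A.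
4. Dialdehyde ⇐ double aldehyde-selective Wacker oxidation ⇐ C9–C11 bond by 1,2-addition of the ring-D acetylide to the ring-B enone.
5. Ring D comes from (R)-carvone (Me then allyl → C18; 1,4-reduction → C14; epoxide/aldehyde → C13; C1 homologation → C11). Ring B comes from (S)-carvone (allyl then Me → C10). Ring order: D and B are bought, then E and A form at once.

Key step: step 11

Remark on the chemistry: 8,14-secogammacerane (onocerane) numbering is used (C1–C10 enone half with rings A/B, C11–C12 linker, C13–C22 saturated half with rings D/E; C13 bears the linker, C14 the secondary methyl, C17 is the fusion CH, C18 the fusion C–CH3, C21 the carbinol, C22 the CMe2). The SMILES encodes (3S,5S,10S,13S,14R,17R,18R,21S), that is a cis A/B junction (H-5 and the C10 methyl on one face) and a trans D/E junction, and the route is built for exactly this isomer.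

**Step 1**
Reactants: 1 (R)-(−)-carvone
Product: 3 (5R,6S)-2,6-dimethyl-5-(prop-1-en-2-yl)cyclohex-2-en-1-one (trans-6-methylcarvone), via lithium dienolate 2 (not isolated)
Conditions: LDA, THF, −78 °C; MeI, −78 → 0 °C
Reagents that add atoms: iodomethane, CI
Why: Kinetic α′-deprotonation gives the cross-conjugated dienolate 2, and enolate alkylation (SN2) puts the methyl on C6 mainly anti to the isopropenyl group; this centre is planarised again in step 2.

**Step 2**
Reactants: 3 trans-6-methylcarvone
Product: 5 (5S,6S)-2,6-dimethyl-6-(prop-2-en-1-yl)-5-(prop-1-en-2-yl)cyclohex-2-en-1-one (allyl trans to isopropenyl), via lithium dienolate 4 (not isolated)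
Conditions: LDA, THF, −78 °C; allyl bromide, −78 → 0 °C
Reagents that add atoms: allyl bromide, C=CCBr
Why: In this second kinetic enolate alkylation the tetrasubstituted dienolate 4 is attacked on the face opposite the neighbouring isopropenyl group, which sets the quaternary carbon (future C18) with the allyl arm trans to isopropenyl, as the trans D/E junction needs.

**Step 3**
Reactants: 5 ring-D enone
Product: 7 (2S,3S,6R)-2,6-dimethyl-2-(prop-2-en-1-yl)-3-(prop-1-en-2-yl)cyclohexan-1-one, via lithium enolate 6 (not isolated)
Conditions: L-Selectride, THF, −78 °C; MeOH quench; NaOMe (cat.), MeOH, rt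
Reagents that add atoms: none
Why: Conjugate (1,4) hydride reduction of the β-unsubstituted, carbonyl-hindered enone leaves both isolated alkenes untouched, and base equilibration of the α-centre puts the methyl (future C14) equatorial, because the axial epimer would be 1,3-diaxial to the axial C18 methyl.

**Step 4**
Reactants: 7 ring-D ketone
Product: 8 4-allyl-4,8-dimethyl-5-(prop-1-en-2-yl)-1-oxaspiro[2.5]octane (epoxide CH2 axial, O equatorial)
Conditions: Me3S+ I−, NaH, DMSO/THF, 0 °C → rt
Reagents that add atoms: trimethylsulfonium iodide, C[S+](C)C.[I-]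
Why: In the Corey–Chaykovsky epoxidation the small unstabilised sulfur ylide adds to hindered 2,2,6-trialkylcyclohexanones along the axial trajectory away from the axial methyl; the new centre is erased in step 5.

**Step 5**
Reactants: 8 spiro-epoxide
Product: 10 (1S,2S,3S,6R)-2,6-dimethyl-2-(prop-2-en-1-yl)-3-(prop-1-en-2-yl)cyclohexane-1-carbaldehyde (CHO equatorial), via axial aldehyde 9 (not isolated)
Conditions: BF3·OEt2 (0.3 equiv), CH2Cl2, −78 °C; aq. NaHCO3; crude + DBU (cat.), CH2Cl2, rt
Reagents that add atoms: none
Why: In the Meinwald rearrangement the Lewis acid opens the epoxide at its tertiary carbon and a 1,2-hydride shift gives aldehyde 9; base epimerisation under thermodynamic control then gives the equatorial aldehyde 10, which fixes C13 trans to the C14 methyl.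

**Step 6**
Reactants: 10 ring-D aldehyde
Product: 11 ring-D alkyne (as 10 with C≡CH in place of CHO; ethynyl, ring methyl at C14, isopropenyl and allyl equatorial, C18 methyl axial)
Conditions: dimethyl (1-diazo-2-oxopropyl)phosphonate, K2CO3, MeOH, 0 °C → rt
Reagents that add atoms: dimethyl (1-diazo-2-oxopropyl)phosphonate, CC(=O)C(=[N+]=[N-])P(=O)(OC)OC
Why: The Seyferth–Gilbert homologation in its Ohira–Bestmann form turns CHO into C≡CH with one added carbon (C11), and the basic medium cannot harm C13 because it is already the thermodynamic epimer.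

**Step 7**
Reactants: 12 (S)-(+)-carvone
Product: 14 (5S,6R)-2-methyl-6-(prop-2-en-1-yl)-5-(prop-1-en-2-yl)cyclohex-2-en-1-one, via lithium dienolate 13 (not isolated)
Conditions: LDA, THF, −78 °C; allyl bromide, −78 → 0 °C
Reagents that add atoms: allyl bromide, C=CCBr
Why: This is a kinetic α′-enolate alkylation as in step 1, with the arm introduced first because the second electrophile decides the configuration of the quaternary carbon.

**Step 8**
Reactants: 14 6-allylcarvone
Product: 16 (5R,6S)-2,6-dimethyl-6-(prop-2-en-1-yl)-5-(prop-1-en-2-yl)cyclohex-2-en-1-one (allyl cis to isopropenyl), via lithium dienolate 15 (not isolated)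
Conditions: LDA, THF, −78 °C; MeI, −78 → 0 °C
Reagents that add atoms: iodomethane, CI
Why: In this enolate alkylation with the reversed order of electrophiles, MeI enters anti to the isopropenyl group, so the arm ends up cis to it; this sets C10 as the cis A/B junction requires.

**Step 9**
Reactants: 11 ring-D alkyne; 16 ring-B enone
Product: 19 C9 triethylsilyl ether of the 1,2-adduct (C9 bears OSiEt3 on the face of the allyl and isopropenyl groups and the alkynyl link to C13 on the face of the C10 methyl), via lithium acetylide 17 (not isolated), via lithium alkoxide 18 (not isolated)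
Conditions: n-BuLi, THF, −78 °C; add 16, −78 → −20 °C; TESOTf, −78 → 0 °C
Reagents that add atoms: triethylsilyl triflate, CC[Si](CC)(CC)OS(=O)(=O)C(F)(F)F
Why: The slim acetylide undergoes 1,2-carbonyl addition to an enone that has no α-proton, on the face that carries only the methyl; in-situ silylation masks the alkoxide (no oxypalladation, no lactol) and keeps C9 as a fully substituted sp3 centre for step 11, and this centre is erased in step 12.

**Step 10**
Reactants: 19 bis(allyl) silyl ether
Product: 20 dialdehyde (both allyl arms converted into 3-oxopropyl arms)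
Conditions: PdCl2(PhCN)2, CuCl2·2H2O, AgNO2 (all cat.), O2 (1 atm), t-BuOH/MeNO2 15:1, rt
Reagents that add atoms: dioxygen, O=O
Why: The nitrite-modified aldehyde-selective Wacker oxidation is known to give aldehydes from allyl groups on quaternary carbons, and the 1,1-disubstituted and trisubstituted alkenes and the shielded internal alkyne are not oxidised under these conditions.

**Step 11**
Reactants: 20 dialdehyde
Product: 22 tetracyclic (3S,21S)-3,21-diol 9-triethylsilyl ether (rings E and A closed), via tricyclic hydroxy aldehyde 21 (not isolated)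
Conditions: Fe(acac)3 (cat.), PhSiH3, EtOH (0.01 M), 50 °C
Reagents that add atoms: none
Why: An iron hydride made from Fe(acac)3 and PhSiH3 transfers H• to the CH2 terminus of each isopropenyl group (Markovnikov MHAT), the tertiary radicals at C22 and C4 add to the aldehyde carbons C21 and C3, and reduction of the alkoxy radicals by Fe(II) with protonation by EtOH makes the reversible addition productive. The closest known reaction types are the iron-catalysed MHAT reductive cyclisation of alkene-tethered ketones and the intermolecular MHAT addition of unactivated alkenes to aldehydes. Ring E closes 6-exo-trig on a chair ring D whose radical carbon (on C17) and arm (on C18) are trans-diequatorial, giving the trans D/E junction, and ring A closes 6-exo-trig from the cis pair on C5 and C10, giving the cis A/B junction, while the junction centres themselves are not touched. C21 is set by C17/C18 through a chair-like transition state with the carbonyl oxygen equatorial (21S); C3 is set because the fully substituted C9 forbids the ring-B conformer with C4 axial (syn-axial clash), so closure runs through the conformer with C4 equatorial and the arm axial, in which an axial carbonyl oxygen would hit C6H2 and the oxygen therefore goes equatorial (3S, OH cis to H-5 and the C10 methyl). The step needs chemoselective MHAT at the two 1,1-disubstituted alkenes, which is secured by the much slower reaction of the hindered trisubstituted C7=C8 alkene and the internal alkyne, by the alkynyl group lying on the ring-B face opposite C4 (no 5-exo-dig path), and by high dilution. One operation thus makes two rings, two quaternary carbons and two carbinol stereocentres and turns a bis-monocycle into the tetracycle.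

**Step 12**
Reactants: 22 tetracyclic silyl ether
Product: 24 3,7,21-triol with the C8=C9–C11≡C12 enyne (7-OH drawn on the convex face), via tertiary carbinol 23 (not isolated)
Conditions: TsOH·H2O (cat.), THF/H2O 4:1, 0 °C → rt
Reagents that add atoms: water, O
Why: Acid cleaves the silyl ether, and the tertiary allylic-propargylic C9–O bond then ionises and water returns at the unhindered terminus C7 (acid-catalysed allylic 1,3-transposition of alkynyl vinyl carbinols), driven by the conjugated tetrasubstituted enyne; the C7 configuration is of no consequence.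

**Step 13**
Reactants: 24 triol
Product: 25 3,21-dihydroxy-8-en-11-yn-7-one
Conditions: MnO2, CH2Cl2, rt
Reagents that add atoms: none
Why: Chemoselective MnO2 oxidation touches only the allylic carbinol, and the two saturated neopentyl carbinols are inert.

**Step 14**
Reactants: 25 ynone diol
Product: 26 target CNP0290352.1
Conditions: H2 (1 atm), Pd/C, EtOAc, rt
Reagents that add atoms: none
Why: Heterogeneous catalytic hydrogenation saturates the alkyne to C11H2–C12H2, the tetrasubstituted enone C=C is too hindered to react, and no stereocentre is formed or touched.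

**Compound list**
1 | (R)-(−)-carvone | CC1=CC[C@@H](C(C)=C)CC1=O | starting material
2 | lithium dienolate of 1 | [Li+].CC1=CC[C@@H](C(C)=C)C=C1[O-] | intermediate
3 | (5R,6S)-6-methylcarvone | CC1=CC[C@@H](C(C)=C)[C@H](C)C1=O | intermediate
4 | lithium dienolate of 3 | [Li+].CC1=CC[C@@H](C(C)=C)C(C)=C1[O-] | intermediate
5 | (5S,6S)-6-allyl-6-methylcarvone (allyl trans to isopropenyl) | CC1=CC[C@@H](C(C)=C)[C@](C)(CC=C)C1=O | intermediate
6 | lithium enolate from 1,4-reduction of 5 | [Li+].CC1=C([O-])[C@@](C)(CC=C)[C@H](C(C)=C)CC1 | intermediate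
7 | (2S,3S,6R)-2-allyl-2,6-dimethyl-3-isopropenylcyclohexanone | C[C@@H]1CC[C@@H](C(C)=C)[C@](C)(CC=C)C1=O | intermediate
8 | spiro-epoxide of 7 (CH2 axial) | C[C@@H]1CC[C@@H](C(C)=C)[C@](C)(CC=C)[C@]12CO2 | intermediate
9 | (1R,2S,3S,6R)-aldehyde (CHO axial) | C[C@@H]1CC[C@@H](C(C)=C)[C@](C)(CC=C)[C@@H]1C=O | intermediate
10 | (1S,2S,3S,6R)-aldehyde (CHO equatorial) | C[C@@H]1CC[C@@H](C(C)=C)[C@](C)(CC=C)[C@H]1C=O | intermediate
11 | ring-D alkyne | C[C@@H]1CC[C@@H](C(C)=C)[C@](C)(CC=C)[C@H]1C#C | intermediate
12 | (S)-(+)-carvone | CC1=CC[C@H](C(C)=C)CC1=O | starting material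
13 | lithium dienolate of 12 | [Li+].CC1=CC[C@H](C(C)=C)C=C1[O-] | intermediate
14 | (5S,6R)-6-allylcarvone | CC1=CC[C@H](C(C)=C)[C@@H](CC=C)C1=O | intermediate
15 | lithium dienolate of 14 | [Li+].CC1=CC[C@H](C(C)=C)C(CC=C)=C1[O-] | intermediate
16 | (5R,6S)-6-allyl-6-methylcarvone (allyl cis to isopropenyl) | CC1=CC[C@H](C(C)=C)[C@](C)(CC=C)C1=O | intermediate
17 | lithium acetylide of 11 | [Li+].[C-]#C[C@H]1[C@H](C)CC[C@@H](C(C)=C)[C@]1(C)CC=C | intermediate
18 | lithium alkoxide of the 1,2-adduct | [Li+].CC1=CC[C@H](C(C)=C)[C@](C)(CC=C)[C@@]1([O-])C#C[C@H]1[C@H](C)CC[C@@H](C(C)=C)[C@]1(C)CC=C | intermediate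
19 | C9 triethylsilyl ether, bis(allyl) | CC1=CC[C@H](C(C)=C)[C@](C)(CC=C)[C@@]1(O[Si](CC)(CC)CC)C#C[C@H]1[C@H](C)CC[C@@H](C(C)=C)[C@]1(C)CC=C | intermediate
20 | dialdehyde | CC1=CC[C@H](C(C)=C)[C@](C)(CCC=O)[C@@]1(O[Si](CC)(CC)CC)C#C[C@H]1[C@H](C)CC[C@@H](C(C)=C)[C@]1(C)CCC=O | intermediate
21 | tricyclic hydroxy aldehyde (ring E closed, ring A open) | CC1=CC[C@H](C(C)=C)[C@](C)(CCC=O)[C@@]1(O[Si](CC)(CC)CC)C#C[C@H]1[C@H](C)CC[C@H]2C(C)(C)[C@@H](O)CC[C@]12C | intermediate
22 | tetracyclic 3,21-diol 9-triethylsilyl ether | CC1=CC[C@@H]2C(C)(C)[C@@H](O)CC[C@]2(C)[C@@]1(O[Si](CC)(CC)CC)C#C[C@H]1[C@H](C)CC[C@H]2C(C)(C)[C@@H](O)CC[C@]12C | intermediate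
23 | tetracyclic 3,9,21-triol (tertiary C9 carbinol) | CC1=CC[C@@H]2C(C)(C)[C@@H](O)CC[C@]2(C)[C@@]1(O)C#C[C@H]1[C@H](C)CC[C@H]2C(C)(C)[C@@H](O)CC[C@]12C | intermediate
24 | 3,7,21-triol, 8-en-11-yne | CC1=C(C#C[C@H]2[C@H](C)CC[C@H]3C(C)(C)[C@@H](O)CC[C@]23C)[C@@]2(C)CC[C@H](O)C(C)(C)[C@H]2C[C@@H]1O | intermediate
25 | 3,21-dihydroxy-8-en-11-yn-7-one | CC1=C(C#C[C@H]2[C@H](C)CC[C@H]3C(C)(C)[C@@H](O)CC[C@]23C)[C@@]2(C)CC[C@H](O)C(C)(C)[C@H]2CC1=O | intermediate
26 | CNP0290352.1, (3S,5S,10S,13S,14R,17R,18R,21S)-3,21-dihydroxy-8,14-secogammacer-8-en-7-one | CC1=C(CC[C@H]2[C@H](C)CC[C@H]3C(C)(C)[C@@H](O)CC[C@]23C)[C@@]2(C)CC[C@H](O)C(C)(C)[C@H]2CC1=O | target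

Total step count: 14. Longest linear sequence: 12 (steps 1–6 and 9–14).

**Steps most likely to fail**

Step 11. The tertiary radicals may be reduced before they cyclise, because addition to C=O is reversible. The second closure may stay incomplete, or facial selectivity at C3 may erode. The fallback changes the acceptor, the oxidation level and the source of stereocontrol. It sets out from 20 and comes back at 22.
- Both aldehydes are converted into nitriles (O-(diphenylphosphinyl)hydroxylamine, toluene, 85 °C) to give the dinitrile F1.
- The known MHAT cyclisation of alkenes onto nitriles (Fe(acac)3, PhSiH3, EtOH, then hydrolytic work-up) gives the 3,21-diketone F2.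
- A reagent-controlled Corey–Bakshi–Shibata reduction follows, using (R)-Me-CBS and catecholborane at −40 °C. The CMe2 side is the large group at both ketones, and no enone is present at this stage. This reduction delivers 22.

Step 10. Anti-Markovnikov selectivity may be lost, the alkenes may isomerise, or palladium may induce ionisation of the silyl ether. The fallback replaces palladium oxidation by hydroboration. It sets out from 19 and comes back at 20.
- Disiamylborane (THF, 0 °C) is selective for the two monosubstituted alkenes over the isopropenyl groups and the shielded alkyne.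
- NaBO3 oxidation then gives the diol F3.
- Dess–Martin periodinane oxidises F3 to 20.

Step 12. The ionised species may dehydrate to a cross-conjugated dienyne, or water may be captured at the alkyne terminus. The fallback replaces ionic solvolysis by a concerted, non-acidic transposition. It sets out from 22 and comes back at 24, as its C7 epimer.
- TBAF (THF) gives the tertiary carbinol 23 in isolated form.
- A rhenium-oxo-catalysed suprafacial 1,3-transposition (Ph3SiOReO3 cat., Et2O, −50 → 0 °C) moves the hydroxyl to C7.
- Apart from the C7 epimer of 24, this fallback makes no new compound (F0).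

**Further compounds**
F1 | step 11 | dinitrile (both arms CH2CH2CN) | CC1=CC[C@H](C(C)=C)[C@](C)(CCC#N)[C@@]1(O[Si](CC)(CC)CC)C#C[C@H]1[C@H](C)CC[C@@H](C(C)=C)[C@]1(C)CCC#N
F2 | step 11 | tetracyclic 3,21-diketone 9-triethylsilyl ether | CC1=CC[C@@H]2C(C)(C)C(=O)CC[C@]2(C)[C@@]1(O[Si](CC)(CC)CC)C#C[C@H]1[C@H](C)CC[C@H]2C(C)(C)C(=O)CC[C@]12C
F3 | step 10 | diol (both arms CH2CH2CH2OH) | CC1=CC[C@H](C(C)=C)[C@](C)(CCCO)[C@@]1(O[Si](CC)(CC)CC)C#C[C@H]1[C@H](C)CC[C@@H](C(C)=C)[C@]1(C)CCCO
F0 | step 12 | none | none
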